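The numbers in the tables are simulated for an exercise, and the scatter is random.

In the stirred vessel of the oak flask the two substrates together, 0.100 M, are the limiting reagent against the 0.125 M of partner fed over 2.0 min, so I keep a ledger of substrate.

| setting | oak | alder | flask |
|---|---|---|---|
| left-handed substrate | 0.050 M | 0.050 M | 0.050 M |
| right-handed substrate | 0.050 M | 0.050 M | 0.050 M |
| partner | 0.125 M (fed, over 2.0 min) | 0.084 M (fed, over 2.0 min) | 0.125 M (fed, over 2.0 min) |
| remark | the very flask that is asked about, followed so far; the fed solution adds 0.50 times the starting volume | run made earlier; the fed solution adds 0.50 times the starting volume | the fed solution adds 0.50 times the starting volume |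
| time |  |  | 40 min |

| run | time / min | left-handed product / % | right-handed substrate / % | achiral form / % | right-handed product / % | left-handed substrate / % |
|---|---|---|---|---|---|---|
| oak | 0.250 | 0.2 | 49.2 | 1.7 | 0 | 49.2 |
| oak | 0.667 | 0.9 | 48.4 | 3.6 | 0.4 | 48.2 |
| oak | 1.33 | 1.2 | 46.9 | 4.8 | 0.5 | 46.0 |
| oak | 3.00 | 6.1 | 43.0 | 6.0 | 3.2 | 40.2 |
| alder | 2.00 | 2.3 | 45.5 | 5.7 | 1.3 | 44.6 |
| alder | 6.00 | 9.2 | 41.1 | 6.0 | 4.4 | 36.3 |
| alder | 10.0 | 14.0 | 36.7 | 5.2 | 7.1 | 32.0 |
| alder | 15.0 | 18.6 | 31.8 | 4.7 | 9.6 | 26.7 |

(standard deviation of a reading: 0.3 percentage points)

- partner is single-handed; left-handed substrate and right-handed substrate are mirror images of each other, charged as a racemate, each of them at the stated concentration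
- charges are per starting volume, the dose included; the dosed solution carries all of it
- the numbers in the tables scatter by 0.3 percentage points (one standard deviation)
- the handed part of partner does not stay in what it makes, so the products of the two hands are mirror images too

- the species that holds most of what was charged as left-handed substrate and right-handed substrate together, at 40 min (left-handed product / left-handed substrate / right-handed product / achiral form / right-handed substrate)
- the largest share itself, whichever of these holds it, in percent of the left-handed substrate and right-handed substrate together charged

At 15.0 min the alder ledger reads 28.2% in the two products, and 8.60% stands in no column. Partner in alder has a midpoint of 0.0699 M between its charge and what the product leaves. I divide product per point lost by that midpoint and call the result the capture number, 46.9 /M, which I take as constant from flask to flask. Alder also gives two readings: the pool of both substrates and achiral form falls at 0.0320 /min, and left-handed product is 66.0% of product. I keep that pace for the oak flask, although it has more partner, and I guess that half of the substrates reach product.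

Pool at 40 min: 27.8%

Product per point lost, at a partner midpoint of 0.100 M: 4.69

Product: 59.5%

Left-handed product: 39.2%

That is larger than the whole pool and larger than the 20.3% of right-handed product, so left-handed product leads in my ledger. The forecast names left-handed product at 38%, between 34% and 42%: “Left-handed product holds the most.” My figure lies above its number and inside its range.

The oak flask gives left-handed product at 40.2%.

    partner + left-handed substrate → left-handed product (k = 0.850 /M/min)
    right-handed substrate ⇌ achiral form (K = 0.180, k = 0.0610 /min)
    partner + right-handed substrate → right-handed product (k = 0.370 /M/min)
    left-handed substrate ⇌ achiral form (K = 0.180, k = 0.0610 /min)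
    achiral form → decomposed reagent (k = 0.0950 /min)

The oak flask holds 62.4% of product against 13.8% of decomposed reagent at 40.0 min, a ratio of 4.52, and the capture number with this flask's own partner midpoint gives 4.40. With 0.50 M of partner, a neighbour has a midpoint of 0.450 M if its substrates are used up, so the capture number gives an estimate of 4.52% lost. That neighbour computes to 4.99% of decomposed reagent, with 52.8% of left-handed product and 41.7% of right-handed product.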